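At early times in the alder run the complex with two exchanged climbs to 18.8% by 3.00 min, and then it barely moves, reading between 16.0% and 20.7% up to 25.0 min. Two chemists read that differently.

| setting | birch | alder | noon | midnight | summer |
|---|---|---|---|---|---|
| starting complex | 0.33 M | 0.33 M | 0.33 M | 0.33 M | 0.33 M |
| incoming ligand | 0.39 equiv | 2.6 equiv | 0.500 equiv | 2.00 equiv | 4.00 equiv |
| protic impurity | 0.0165 M | 0.0165 M | 0.0165 M | 0.0165 M | 0.0165 M |
| remark | run made earlier | run made earlier |  |  |  |
| time |  |  | 25 min | 25 min | 25 min |

| run | time / min | complex with two exchanged / % | complex with three exchanged / % | starting complex / % |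
|---|---|---|---|---|
| birch | 2.00 | 0.7 | 0.4 | 66.4 |
| birch | 3.00 | 0.8 | 0.1 | 59.3 |
| birch | 5.00 | 2.1 | 0.6 | 49.1 |
| birch | 8.00 | 2.1 | 0 | 40.5 |
| birch | 10.0 | 2.2 | 0.5 | 36.5 |
| birch | 15.0 | 3.4 | 0 | 29.5 |
| birch | 25.0 | 3.3 | 0.7 | 23.2 |
| alder | 2.00 | 13.9 | 5.7 | 19.7 |
| alder | 3.00 | 18.8 | 11.9 | 11.3 |
| alder | 5.00 | 19.7 | 22.2 | 4.7 |
| alder | 8.00 | 20.7 | 36.7 | 2.1 |
| alder | 10.0 | 20.3 | 42.8 | 0.7 |
| alder | 15.0 | 17.0 | 52.1 | 0.9 |
| alder | 25.0 | 16.0 | 61.8 | 1.0 |

(scatter of a reading: 0.5 percentage points)

1. final complex with two exchanged, as a percentage of the starting complex charged, for each flask in turn (noon, midnight, summer)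

- the numbers in the tables scatter by 0.5 percentage points (one standard deviation)

The first sees a plateau, a level this form keeps once it is reached, so summer should end near alder's 16.0%. The second sees a form that is fed and drained at once, its drain growing with the incoming ligand still free.

The second puts a number on the drain. In alder, between 5.00 min and 8.00 min, the complex with three exchanged rises from 22.2% to 36.7%, so each minute about 0.239 min⁻¹ of the two-exchanged complex moves on. Counting the unread share as complex with one exchanged, after setting aside the impurity's share, leaves about 0.893 equivalents free. That gives 0.268 min⁻¹ per equivalent. Hence the sweep half-life, the time in which the two-exchanged complex would halve with one equivalent of free ligand and no feed, is 2.59 min; it shortens in proportion to the free ligand.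

Summer's charge exceeds 3 per complex by 1.00 equivalent, so the sweep stays open, and its half-life is shorter than the run. Bare decay from alder's top over the remaining time gives 0.218%. That is a lower mark, since feed continues, so I expect a low figure.

At the other end two exchanges need two ligands, so the amount should go with the square of the charge, and birch's reading scales to 5.42% for noon. Between the ends, midnight's ligand is the limiting reagent, and I take alder's top, 20.7%.

The forecast says 4.5%, 20% and 2%, because at the highest charge “ligand stays in excess”.

The flasks give 5.37% for noon, 21.2% for midnight and 4.46% for summer.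

    starting complex + incoming ligand ⇌ leaving ligand + complex with one exchanged (K = 92.0, k = 0.0190 L mol⁻¹ s⁻¹)
    complex with one exchanged + incoming ligand ⇌ leaving ligand + complex with two exchanged (K = 49.0, k = 0.00670 L mol⁻¹ s⁻¹)
    complex with two exchanged + incoming ligand ⇌ leaving ligand + complex with three exchanged (K = 47.0, k = 0.0120 L mol⁻¹ s⁻¹)
    protic impurity + starting complex → quenched substrate (k = 2.00 L mol⁻¹ s⁻¹)
    2 starting complex → homo dimer (k = 0.00220 L mol⁻¹ s⁻¹)

In summer the two-exchanged complex stands at 8.00% after 12.5 min, 4.46% after 25.0 min and 3.99% after 250 min, so it levels off. Summer's final 1.30 equivalents of free ligand make the sweep half-life 2.00 min. Midnight's 0.141 equivalents stretch this reckoned half-life to 18.4 min. Midnight's two-exchanged complex reads 21.4% after 12.5 min and 21.2% after 25.0 min, as flat as the first chemist's view has it, yet midnight's complex with three exchanged rises from 30.2% to 39.4% over the same stretch, and midnight's two-exchanged complex stands at 25.0% after 250 min.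

(Readings and results were computed for substances that don't exist; scatter was added.)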